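**Retrosynthetic overview**

1. 28 ⇐ acyloin 26 (oxidation to the diosphenol) ⇐ keto ketal 23 (electron-transfer reduction at C7, acetylation, one acidolysis for ketal, silyl ether and tert-butyl ester).
2. Ring A is made last, both bonds from one three-carbon linchpin: C2–C3 by adding 1-lithio-1-methoxyallene (an acryloyl-anion equivalent) to the C2 aldehyde 18; C4–C5 by intramolecular Mukaiyama–Michael attack of the methoxyallene on the β-methyl enone of ring B (C5 quaternary centre, cis fusion).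
3. 18 ⇐ ketone 14 (dehydrogenation, conjugate methylation/Saegusa for C19 and the enone); C13 by cross-metathesis, then Cu-catalysed asymmetric methyl addition.
4. 14 ⇐ enone 8 by anti conjugate addition of a butenyl copper reagent (C9); 8 ⇐ 1 by Pd-catalysed decarboxylative asymmetric allylation (C10) and Stork–Danheiser transposition.
5. Ring order: ring B comes from starting material 1; ring A is annulated onto it in steps 11–12.

Assumption: atoms are labelled by clerodane numbering (ring A = C1–C5 and C10; ring B = C5–C10; side chain C11–C16; C17 on C8, C18 on C4, C19 on C5, C20 on C9), and 1 is taken as purchasable (otherwise one step from 2-methylcyclohexane-1,3-dione, EtOH, TsOH).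

**Route**

Step 1
Reactants: 1 3-ethoxy-2-methylcyclohex-2-en-1-one; 2 allyl chloroformate
Product: 3 allyl 5-ethoxy-6-methylcyclohexa-1,5-dien-1-yl carbonate
Conditions: LiN(SiMe3)2, TMEDA, THF, −78 °C; then 2, −78 °C
Reagents that add atoms: none
Why: Kinetic α′-deprotonation of the vinylogous ester gives the cross-conjugated lithium dienolate, which TMEDA steers to O-acylation by the chloroformate (enol carbonate formation).

Step 2
Reactants: 3 allyl 5-ethoxy-6-methylcyclohexa-1,5-dien-1-yl carbonate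
Product: 4 (R)-6-allyl-3-ethoxy-2-methylcyclohex-2-en-1-one
Conditions: Pd2(dba)3·CHCl3 (2.5 mol%), (R,R)-ANDEN-phenyl Trost ligand (5.5 mol%), 1,4-dioxane, 23 °C
Reagents that add atoms: none
Why: Decarboxylative asymmetric allylic alkylation (Tsuji–Trost type): loss of CO2 gives a chiral π-allylpalladium enolate ion pair that recombines at C6 faster than proton exchange, so the ligand sets the tertiary centre (clerodane C10, R) without bis-allylation (the ligand antipode is used if the sense of induction proves opposite).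

Step 3
Reactants: 4 (R)-6-allyl-3-ethoxy-2-methylcyclohex-2-en-1-one
Product: 6 (R)-4-allyl-2,3-dimethylcyclohex-2-en-1-one, via lithium alkoxide 5 (not isolated)
Conditions: MeLi, Et2O, −78 → 0 °C; then 1 M aq HCl, THF, 0 °C → rt
Reagents that add atoms: methyllithium ([Li]C); water (O)
Why: Stork–Danheiser transposition: 1,2-addition of MeLi (C20), then acid hydrolysis of the enol ether and dehydration give the transposed tetrasubstituted enone and leave the γ-stereocentre untouched.

Step 4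
Reactants: 6 (R)-4-allyl-2,3-dimethylcyclohex-2-en-1-one
Product: 8 (R)-4-(2,2-dimethoxyethyl)-2,3-dimethylcyclohex-2-en-1-one, via aldehyde 7 (not isolated)
Conditions: O3 (1 equiv), CH2Cl2/MeOH, −78 °C; Me2S; then HC(OMe)3, PPTS (cat.), MeOH, rt
Reagents that add atoms: trimethyl orthoformate (COC(OC)OC)
Why: Ozonolysis takes the electron-rich terminal alkene in preference to the electron-poor tetrasubstituted enone alkene, and the C2 aldehyde is masked at once as its dimethyl acetal so that it survives the organometallic steps.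

Step 5
Reactants: 8 (R)-4-(2,2-dimethoxyethyl)-2,3-dimethylcyclohex-2-en-1-one; 9 but-3-en-1-ylmagnesium bromide
Product: 10 (3R,4R)-3-(but-3-en-1-yl)-4-(2,2-dimethoxyethyl)-2,3-dimethyl-1-(trimethylsilyloxy)cyclohex-1-ene
Conditions: CuBr·SMe2 (20 mol%), Me3SiCl, HMPA, THF, −78 → −30 °C; Et3N, pentane work-up
Reagents that add atoms: chlorotrimethylsilane (C[Si](C)(C)Cl)
Why: Copper-catalysed, silyl-chloride-accelerated 1,4-addition: allylic 1,2-strain against the C9 methyl holds the C10 arm pseudoaxial, so the butenyl group (C11–C14) enters anti to it and C9 becomes quaternary with its chain trans and its methyl cis to the C10 arm, the enolate being trapped as the enol silane that later shields the ketone.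

Step 6
Reactants: 10 (3R,4R)-3-(but-3-en-1-yl)-4-(2,2-dimethoxyethyl)-2,3-dimethyl-1-(trimethylsilyloxy)cyclohex-1-ene; 11 tert-butyl acrylate
Product: 12 tert-butyl (E)-5-[(1R,6R)-6-(2,2-dimethoxyethyl)-1,2-dimethyl-3-(trimethylsilyloxy)cyclohex-2-en-1-yl]pent-2-enoate
Conditions: 11 (5 equiv), second-generation Grubbs catalyst (5 mol%), CH2Cl2, 40 °C
Reagents that add atoms: none
Why: Olefin cross-metathesis of the only terminal alkene with the acrylate gives the (E)-enoate, the tetrasubstituted enol silane and the acetal being inert.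

Step 7
Reactants: 12 tert-butyl (E)-5-[(1R,6R)-6-(2,2-dimethoxyethyl)-1,2-dimethyl-3-(trimethylsilyloxy)cyclohex-2-en-1-yl]pent-2-enoate
Product: 14 tert-butyl (3R)-5-[(1R,2S,6R)-6-(2,2-dimethoxyethyl)-1,2-dimethyl-3-oxocyclohexyl]-3-methylpentanoate, via methylated enol silane 13 (not isolated)
Conditions: MeMgBr, CuI (5 mol%), (R)-Tol-BINAP (7.5 mol%), t-BuOMe, −20 °C; aq NH4Cl; then K2CO3 (cat.), MeOH, rt
Reagents that add atoms: methylmagnesium bromide (C[Mg]Br)
Why: Copper/Tol-BINAP-catalysed asymmetric conjugate addition of the methyl Grignard reagent to the (E)-enoate sets C13 (R) under catalyst control (ligand antipode if the sense proves opposite) while the enol silane keeps the ring ketone out of reach, and methanolysis then frees the ketone with the C8 methyl settling equatorial, cis to the C9 methyl (about 4:1 estimated from conformational analysis; re-equilibrated in step 12).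

Step 8
Reactants: 14 tert-butyl (3R)-5-[(1R,2S,6R)-6-(2,2-dimethoxyethyl)-1,2-dimethyl-3-oxocyclohexyl]-3-methylpentanoate
Product: 15 tert-butyl (3R)-5-[(1R,2S,6S)-6-(2,2-dimethoxyethyl)-1,2-dimethyl-3-oxocyclohex-4-en-1-yl]-3-methylpentanoate
Conditions: IBX, DMSO/PhF, 70 °C
Reagents that add atoms: none
Why: IBX dehydrogenation of the ketone can only go toward C6–C5, because the other α-carbon (C8) is flanked by quaternary C9.

Step 9
Reactants: 15 tert-butyl (3R)-5-[(1R,2S,6S)-6-(2,2-dimethoxyethyl)-1,2-dimethyl-3-oxocyclohex-4-en-1-yl]-3-methylpentanoate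
Product: 17 tert-butyl (3R)-5-[(1R,2S,6S)-6-(2,2-dimethoxyethyl)-1,2,5-trimethyl-3-oxocyclohex-4-en-1-yl]-3-methylpentanoate, via enol silane 16 (not isolated)
Conditions: MeMgBr, CuBr·SMe2 (10 mol%), Me3SiCl, HMPA, THF, −78 °C; then Pd(OAc)2 (10 mol%), O2 (1 atm), DMSO, rt
Reagents that add atoms: methylmagnesium bromide (C[Mg]Br)
Why: Copper-catalysed conjugate methylation (C19) with silyl trapping, then Saegusa–Ito oxidation of the crude enol silane, re-installs the double bond as the β-methyl enone needed for ring closure and erases the temporary C5 stereocentre.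

Step 10
Reactants: 17 tert-butyl (3R)-5-[(1R,2S,6S)-6-(2,2-dimethoxyethyl)-1,2,5-trimethyl-3-oxocyclohex-4-en-1-yl]-3-methylpentanoate
Product: 18 tert-butyl (3R)-3-methyl-5-[(1R,2S,6S)-1,2,5-trimethyl-3-oxo-6-(2-oxoethyl)cyclohex-4-en-1-yl]pentanoate
Conditions: AcOH/THF/H2O (3:1:1), 40 °C
Reagents that add atoms: water (O)
Why: Mild acid hydrolysis of the dimethyl acetal frees the C2 aldehyde without touching the tert-butyl ester or the enone.

Step 11
Reactants: 18 tert-butyl (3R)-3-methyl-5-[(1R,2S,6S)-1,2,5-trimethyl-3-oxo-6-(2-oxoethyl)cyclohex-4-en-1-yl]pentanoate; 19 methoxyallene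
Product: 21 tert-butyl (3R)-5-[(1R,2S,6S)-6-[3-methoxy-2-(triethylsilyloxy)penta-3,4-dien-1-yl]-1,2,5-trimethyl-3-oxocyclohex-4-en-1-yl]-3-methylpentanoate (C2 epimers), via lithium alkoxide 20 (not isolated)
Conditions: 19, n-BuLi, THF, −40 °C; 18, −78 °C; then Et3SiCl, −78 → 0 °C
Reagents that add atoms: chlorotriethylsilane (CC[Si](CC)(CC)Cl)
Why: 1-Lithio-1-methoxyallene is an acyl-anion (acryloyl-anion) equivalent whose carbanionic C3, the future ketone carbon, adds 1,2 to the aldehyde C2 far faster than to the hindered enone or the ester, joining two carbonyl-level carbons as a protected acyloin whose new C2 centre (both epimers) is later oxidized away.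

Step 12
Reactants: 21 tert-butyl (3R)-5-[(1R,2S,6S)-6-[3-methoxy-2-(triethylsilyloxy)penta-3,4-dien-1-yl]-1,2,5-trimethyl-3-oxocyclohex-4-en-1-yl]-3-methylpentanoate
Product: 23 tert-butyl (13R)-3,3-dimethoxy-7-oxo-2-(triethylsilyloxy)-cis-clerod-4(18)-en-15-oate (C5/C8/C9/C10 as in 28; C2 epimers), via enol silane ketal 22 (not isolated)
Conditions: Me3SiOTf (1.2 equiv), 2,6-di-tert-butyl-4-methylpyridine, CH2Cl2, −78 °C; MeOH, −78 → 0 °C; then K2CO3, MeOH, rt
Reagents that add atoms: methanol (CO)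
Why: Proposed new method: Me3SiOTf silylates the enone to a siloxyallyl cation and the nucleophilic central allene carbon (C4), held by the C10 tether, attacks C5 on the tether face in a 6-(enolendo)-exo-trig Mukaiyama–Michael closure that gives the cis ring fusion and the C5 quaternary centre, the resulting α-methylene oxocarbenium ion being captured by methanol as the ketal (which keeps C3 masked for the next step), the closest known chemistry being the allenyl-ether Nazarov cyclization, where the same allene carbon bonds to an enone β-carbon, and intramolecular Mukaiyama–Michael and Hosomi–Sakurai additions to 3-methylcyclohexenones; K2CO3/MeOH then cleaves the enol silane and equilibrates C8 to the equatorial methyl.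

Step 13
Reactants: 23 tert-butyl (13R)-3,3-dimethoxy-7-oxo-2-(triethylsilyloxy)-cis-clerod-4(18)-en-15-oate
Product: 24 tert-butyl (7S,13R)-7-hydroxy-3,3-dimethoxy-2-(triethylsilyloxy)-cis-clerod-4(18)-en-15-oate
Conditions: SmI2 (2.5 equiv), H2O, Et3N, THF, 0 °C
Reagents that add atoms: none
Why: Electron-transfer reduction through the ketyl and carbanion, as with dissolving metals, is expected to give the thermodynamically preferred equatorial 7-alcohol (trans to the C8 methyl), whereas hydride reagents, whose axial approach is blocked by C4 and the C9 methyl, would give the axial epimer; ketal, silyl ether, ester and isolated alkene survive.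

Step 14
Reactants: 24 tert-butyl (7S,13R)-7-hydroxy-3,3-dimethoxy-2-(triethylsilyloxy)-cis-clerod-4(18)-en-15-oate
Product: 25 tert-butyl (7S,13R)-7-acetoxy-3,3-dimethoxy-2-(triethylsilyloxy)-cis-clerod-4(18)-en-15-oate
Conditions: Ac2O, pyridine, DMAP (cat.), CH2Cl2, rt
Reagents that add atoms: acetic anhydride (CC(=O)OC(C)=O)
Why: DMAP-catalysed acetylation of the only free hydroxyl, which is equatorial and accessible, while C2–O is silylated and C3 is a ketal.

Step 15
Reactants: 25 tert-butyl (7S,13R)-7-acetoxy-3,3-dimethoxy-2-(triethylsilyloxy)-cis-clerod-4(18)-en-15-oate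
Product: 26 (7S,13R)-7-acetoxy-2-hydroxy-3-oxo-cis-clerod-4(18)-en-15-oic acid (C2 epimers)
Conditions: TFA/CH2Cl2/H2O (10:10:1), 0 °C → rt
Reagents that add atoms: water (O)
Why: One acid treatment hydrolyses the allylic ketal to the α-methylene ketone, removes the triethylsilyl ether and cleaves the tert-butyl ester as isobutene, the secondary acetate being acid-stable and the exocyclic alkene unable to migrate because C5 is quaternary.

Step 16
Reactants: 26 (7S,13R)-7-acetoxy-2-hydroxy-3-oxo-cis-clerod-4(18)-en-15-oic acid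
Product: 28 (5S,7S,8S,9R,10R,13R)-7-acetoxy-2-hydroxy-3-oxo-cis-cleroda-1,4(18)-dien-15-oic acid (CNP0257844.1), via diketone 27 (not isolated)
Conditions: Dess–Martin periodinane, CH2Cl2, 0 °C → rt
Reagents that add atoms: none
Why: Dess–Martin oxidation of the acyloin gives the 1,2-dione, which can enolize only toward C1 (C4 carries no hydrogen) and does so spontaneously to the conjugated, hydrogen-bonded diosphenol.

**Compound list**

1 | 3-ethoxy-2-methylcyclohex-2-en-1-one | CCOC1=C(C)C(=O)CCC1 | starting material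
2 | allyl chloroformate | C=CCOC(Cl)=O | starting material
3 | allyl 5-ethoxy-6-methylcyclohexa-1,5-dien-1-yl carbonate | C=CCOC(=O)OC1=CCCC(OCC)=C1C | intermediate
4 | (R)-6-allyl-3-ethoxy-2-methylcyclohex-2-en-1-one | CCOC1=C(C)C(=O)[C@@H](CC=C)CC1 | intermediate
5 | lithium (6R)-6-allyl-3-ethoxy-1,2-dimethylcyclohex-2-en-1-olate (carbinol epimers) | CCOC1=C(C)C(C)([O-])[C@@H](CC=C)CC1.[Li+] | intermediate (not isolated)
6 | (R)-4-allyl-2,3-dimethylcyclohex-2-en-1-one | O=C1CC[C@H](CC=C)C(C)=C1C | intermediate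
7 | (R)-2-(2,3-dimethyl-4-oxocyclohex-2-en-1-yl)acetaldehyde | O=C1CC[C@H](CC=O)C(C)=C1C | intermediate (not isolated)
8 | (R)-4-(2,2-dimethoxyethyl)-2,3-dimethylcyclohex-2-en-1-one | O=C1CC[C@H](CC(OC)OC)C(C)=C1C | intermediate
9 | but-3-en-1-ylmagnesium bromide | C=CCC[Mg]Br | starting material
10 | (3R,4R)-3-(but-3-en-1-yl)-4-(2,2-dimethoxyethyl)-2,3-dimethyl-1-(trimethylsilyloxy)cyclohex-1-ene | C[Si](C)(C)OC1=C(C)[C@](C)(CCC=C)[C@@H](CC(OC)OC)CC1 | intermediate
11 | tert-butyl acrylate | C=CC(=O)OC(C)(C)C | starting material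
12 | tert-butyl (E)-5-[(1R,6R)-6-(2,2-dimethoxyethyl)-1,2-dimethyl-3-(trimethylsilyloxy)cyclohex-2-en-1-yl]pent-2-enoate | C[Si](C)(C)OC1=C(C)[C@](C)(CC/C=C/C(=O)OC(C)(C)C)[C@@H](CC(OC)OC)CC1 | intermediate
13 | tert-butyl (3R)-5-[(1R,6R)-6-(2,2-dimethoxyethyl)-1,2-dimethyl-3-(trimethylsilyloxy)cyclohex-2-en-1-yl]-3-methylpentanoate | C[Si](C)(C)OC1=C(C)[C@](C)(CC[C@@H](C)CC(=O)OC(C)(C)C)[C@@H](CC(OC)OC)CC1 | intermediate (not isolated)
14 | tert-butyl (3R)-5-[(1R,2S,6R)-6-(2,2-dimethoxyethyl)-1,2-dimethyl-3-oxocyclohexyl]-3-methylpentanoate | O=C1CC[C@H](CC(OC)OC)[C@@](C)(CC[C@@H](C)CC(=O)OC(C)(C)C)[C@@H]1C | intermediate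
15 | tert-butyl (3R)-5-[(1R,2S,6S)-6-(2,2-dimethoxyethyl)-1,2-dimethyl-3-oxocyclohex-4-en-1-yl]-3-methylpentanoate | O=C1C=C[C@H](CC(OC)OC)[C@@](C)(CC[C@@H](C)CC(=O)OC(C)(C)C)[C@@H]1C | intermediate
16 | tert-butyl (3R)-5-[6-(2,2-dimethoxyethyl)-1,2,5-trimethyl-3-(trimethylsilyloxy)cyclohex-3-en-1-yl]-3-methylpentanoate (5-methyl trans to the 6-arm; other centres as in 15) | C[Si](C)(C)OC1=C[C@@H](C)[C@H](CC(OC)OC)[C@@](C)(CC[C@@H](C)CC(=O)OC(C)(C)C)[C@@H]1C | intermediate (not isolated)
17 | tert-butyl (3R)-5-[(1R,2S,6S)-6-(2,2-dimethoxyethyl)-1,2,5-trimethyl-3-oxocyclohex-4-en-1-yl]-3-methylpentanoate | O=C1C=C(C)[C@H](CC(OC)OC)[C@@](C)(CC[C@@H](C)CC(=O)OC(C)(C)C)[C@@H]1C | intermediate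
18 | tert-butyl (3R)-3-methyl-5-[(1R,2S,6S)-1,2,5-trimethyl-3-oxo-6-(2-oxoethyl)cyclohex-4-en-1-yl]pentanoate | O=C1C=C(C)[C@H](CC=O)[C@@](C)(CC[C@@H](C)CC(=O)OC(C)(C)C)[C@@H]1C | intermediate
19 | methoxyallene (1-methoxypropa-1,2-diene) | COC=C=C | starting material
20 | lithium alkoxide of the methoxyallene adduct of 18 (C2 epimers) | O=C1C=C(C)[C@H](CC([O-])C(OC)=C=C)[C@@](C)(CC[C@@H](C)CC(=O)OC(C)(C)C)[C@@H]1C.[Li+] | intermediate (not isolated)
21 | tert-butyl (3R)-5-[(1R,2S,6S)-6-[3-methoxy-2-(triethylsilyloxy)penta-3,4-dien-1-yl]-1,2,5-trimethyl-3-oxocyclohex-4-en-1-yl]-3-methylpentanoate (C2 epimers) | O=C1C=C(C)[C@H](CC(O[Si](CC)(CC)CC)C(OC)=C=C)[C@@](C)(CC[C@@H](C)CC(=O)OC(C)(C)C)[C@@H]1C | intermediate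
22 | tert-butyl (13R)-3,3-dimethoxy-2-(triethylsilyloxy)-7-(trimethylsilyloxy)-cis-cleroda-4(18),6-dien-15-oate (C2 epimers) | C=C1C(OC)(OC)C(O[Si](CC)(CC)CC)C[C@@H]2[C@@](C)(CC[C@@H](C)CC(=O)OC(C)(C)C)[C@H](C)C(O[Si](C)(C)C)=C[C@]12C | intermediate (not isolated)
23 | tert-butyl (13R)-3,3-dimethoxy-7-oxo-2-(triethylsilyloxy)-cis-clerod-4(18)-en-15-oate (C5, C8, C9, C10 as in 28; C2 epimers) | C=C1C(OC)(OC)C(O[Si](CC)(CC)CC)C[C@@H]2[C@@](C)(CC[C@@H](C)CC(=O)OC(C)(C)C)[C@H](C)C(=O)C[C@]12C | intermediate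
24 | tert-butyl (7S,13R)-7-hydroxy-3,3-dimethoxy-2-(triethylsilyloxy)-cis-clerod-4(18)-en-15-oate (C2 epimers) | C=C1C(OC)(OC)C(O[Si](CC)(CC)CC)C[C@@H]2[C@@](C)(CC[C@@H](C)CC(=O)OC(C)(C)C)[C@H](C)[C@@H](O)C[C@]12C | intermediate
25 | tert-butyl (7S,13R)-7-acetoxy-3,3-dimethoxy-2-(triethylsilyloxy)-cis-clerod-4(18)-en-15-oate (C2 epimers) | C=C1C(OC)(OC)C(O[Si](CC)(CC)CC)C[C@@H]2[C@@](C)(CC[C@@H](C)CC(=O)OC(C)(C)C)[C@H](C)[C@@H](OC(C)=O)C[C@]12C | intermediate
26 | (7S,13R)-7-acetoxy-2-hydroxy-3-oxo-cis-clerod-4(18)-en-15-oic acid (C2 epimers) | C=C1C(=O)C(O)C[C@@H]2[C@@](C)(CC[C@@H](C)CC(=O)O)[C@H](C)[C@@H](OC(C)=O)C[C@]12C | intermediate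
27 | (7S,13R)-7-acetoxy-2,3-dioxo-cis-clerod-4(18)-en-15-oic acid | C=C1C(=O)C(=O)C[C@@H]2[C@@](C)(CC[C@@H](C)CC(=O)O)[C@H](C)[C@@H](OC(C)=O)C[C@]12C | intermediate (not isolated)
28 | (5S,7S,8S,9R,10R,13R)-7-acetoxy-2-hydroxy-3-oxo-cis-cleroda-1,4(18)-dien-15-oic acid (CNP0257844.1) | C=C1C(=O)C(O)=C[C@@H]2[C@@](C)(CC[C@@H](C)CC(=O)O)[C@H](C)[C@@H](OC(C)=O)C[C@]12C | target

**Step count and risks**

Total steps: 16. Longest linear sequence: 16 (the route is linear from 1; all other inputs are purchased).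

Steps most likely to fail:

Step 12 (ring A closure). The allenyl ether may hydrolyse or ionize before its central carbon reaches the hindered β-carbon, and C5 is formed next to quaternary C9. The fallback sets out from aldehyde 18 and returns at acyloin acid 26; it closes ring A with an allylsilane and builds the C3 ketone and C4 methylene afterwards. 2-Lithio-3-(trimethylsilyl)propene (from 2-bromoallyltrimethylsilane and t-BuLi) is added to 18 and the alkoxide is silylated with Et3SiCl to give the allylsilane silyl ether F1. EtAlCl2 in CH2Cl2 at −78 °C closes ring A by intramolecular Hosomi–Sakurai addition to the enone, giving the cis-fused 3-methylene ketone F2. SmI2/H2O/Et3N gives the equatorial 7-alcohol F3 and Ac2O/DMAP its acetate F4. Ozonolysis (O3, then Me2S) of the exocyclic alkene gives the 3-ketone F5. α-Methylenation at C4 with paraformaldehyde and N-methylanilinium trifluoroacetate gives the α-methylene ketone F6. TFA/CH2Cl2/H2O then removes the silyl ether and the tert-butyl ester to give 26.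

Step 5 (quaternary C9). A primary alkyl copper reagent may not add to the tetrasubstituted, γ-branched enone. The fallback sets out from enone 8 and returns at ketone 14; it makes the C9–C11 bond with a smaller sp2 nucleophile, the C12–C13 bond by cross-coupling, and sets C13 by hydride instead of methyl delivery. Vinylmagnesium bromide, CuBr·SMe2 and Me3SiCl give the vinyl enol silane F7. 9-BBN hydroborates the vinyl group to the alkylborane F8. Suzuki–Miyaura coupling of F8 with tert-butyl (Z)-3-iodobut-2-enoate (Pd(dppf)Cl2, aq K3PO4, DMF, which also hydrolyses the enol silane) gives the (Z)-enoate ketone F9. Copper hydride conjugate reduction (Cu(OAc)2, DTBM-SEGPHOS enantiomer chosen for 13R, PMHS, t-BuOH, toluene) then gives 14.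

Step 13 (C7 configuration). The samarium reduction may not give the equatorial alcohol cleanly. The fallback sets out from ketone 23 and returns at alcohol 24; it separates reduction from stereocontrol. NaBH4 in MeOH at 0 °C gives mainly the axial 7-epi alcohol F10 by equatorial hydride attack. The carbinol centre is then equilibrated by reversible hydrogen transfer (Ru(CO)2Cl(η5-C5Ph5), KOt-Bu, toluene, rt to 60 °C) to the equatorial alcohol 24, which is favoured because the axial hydroxyl is syn-diaxial to C4 and the C9 methyl.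

Further compounds
F1 | step 12 | tert-butyl (3R)-3-methyl-5-[(1R,2S,6S)-1,2,5-trimethyl-3-oxo-6-{2-(triethylsilyloxy)-3-[(trimethylsilyl)methyl]but-3-en-1-yl}cyclohex-4-en-1-yl]pentanoate (carbinol epimers) | O=C1C=C(C)[C@H](CC(O[Si](CC)(CC)CC)C(=C)C[Si](C)(C)C)[C@@](C)(CC[C@@H](C)CC(=O)OC(C)(C)C)[C@@H]1C
F2 | step 12 | cis-fused bicyclic ketone, ring A with C2–OSiEt3, exocyclic methylene on C3 and C4H2, C7 ketone, tert-butyl ester (otherwise as 23) | C1C(=C)C(O[Si](CC)(CC)CC)C[C@@H]2[C@@](C)(CC[C@@H](C)CC(=O)OC(C)(C)C)[C@H](C)C(=O)C[C@]12C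
F3 | step 12 | (7S)-7-alcohol of F2 | C1C(=C)C(O[Si](CC)(CC)CC)C[C@@H]2[C@@](C)(CC[C@@H](C)CC(=O)OC(C)(C)C)[C@H](C)[C@@H](O)C[C@]12C
F4 | step 12 | 7-acetate of F3 | C1C(=C)C(O[Si](CC)(CC)CC)C[C@@H]2[C@@](C)(CC[C@@H](C)CC(=O)OC(C)(C)C)[C@H](C)[C@@H](OC(C)=O)C[C@]12C
F5 | step 12 | 3-ketone from F4 (ring A: C2–OSiEt3, C3=O, C4H2) | C1C(=O)C(O[Si](CC)(CC)CC)C[C@@H]2[C@@](C)(CC[C@@H](C)CC(=O)OC(C)(C)C)[C@H](C)[C@@H](OC(C)=O)C[C@]12C
F6 | step 12 | tert-butyl (7S,13R)-7-acetoxy-3-oxo-2-(triethylsilyloxy)-cis-clerod-4(18)-en-15-oate | C=C1C(=O)C(O[Si](CC)(CC)CC)C[C@@H]2[C@@](C)(CC[C@@H](C)CC(=O)OC(C)(C)C)[C@H](C)[C@@H](OC(C)=O)C[C@]12C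
F7 | step 5 | 4-(2,2-dimethoxyethyl)-2,3-dimethyl-1-(trimethylsilyloxy)-3-vinylcyclohex-1-ene (ring centres as in 10) | C[Si](C)(C)OC1=C(C)[C@](C)(C=C)[C@@H](CC(OC)OC)CC1
F8 | step 5 | B-alkyl-9-borabicyclo[3.3.1]nonane from hydroboration of F7 | C[Si](C)(C)OC1=C(C)[C@](C)(CCB2C3CCCC2CCC3)[C@@H](CC(OC)OC)CC1
F9 | step 5 | tert-butyl (Z)-5-[(1R,2S,6R)-6-(2,2-dimethoxyethyl)-1,2-dimethyl-3-oxocyclohexyl]-3-methylpent-2-enoate | O=C1CC[C@H](CC(OC)OC)[C@@](C)(CC/C(C)=C\C(=O)OC(C)(C)C)[C@@H]1C
F10 | step 13 | tert-butyl (7R,13R)-7-hydroxy-3,3-dimethoxy-2-(triethylsilyloxy)-cis-clerod-4(18)-en-15-oate (7-epimer of 24) | C=C1C(OC)(OC)C(O[Si](CC)(CC)CC)C[C@@H]2[C@@](C)(CC[C@@H](C)CC(=O)OC(C)(C)C)[C@H](C)[C@H](O)C[C@]12C
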